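## Retrosynthetic overview

1. The last bonds cut are the two aryl O–Si bonds (global desilylation) and, before that, the two enol-ester O–C(=O) bonds on the quinone. This leaves a bis-silyl-protected 2,5-dihydroxy-3,6-bis(4-hydroxyphenyl)-1,4-benzoquinone and two (2Z,4S,5S)-4,5-epoxyhex-2-enoate units.
2. Enabling feature: the six carbons of the quinone ring are two identical three-carbon units (aryl-bearing carbon, ring carbonyl carbon, O-acyl-bearing carbon) related by the inversion centre of the ring. The ring already stands at the oxidation level of two arylpyruvic esters minus two methanol.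
3. Both ring bonds that join an aryl-bearing carbon to the neighbouring O-acyl-bearing carbon are therefore cut together. The whole ring comes from a head-to-tail Claisen–Dieckmann cyclodimerisation of one silyl-protected methyl 4-hydroxyphenylpyruvate, made from 4-bromophenol by silylation, Cu-catalysed Grignard opening of methyl glycidate and oxidation.
4. Side chain: Sharpless epoxidation of (E)-crotyl alcohol sets both stereocentres; oxidation, Still–Gennari Z-olefination and anhydrous ester cleavage give the potassium carboxylate.
5. Ring order: the benzene rings are bought; the quinone ring is formed in step 4; the oxirane ring is formed in step 5 on the separate branch; the branches meet in step 9.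

Key step: step 4

Remark: the hydroxyquinone is treated as the 2,5-dihydroxy-1,4-benzoquinone tautomer of the 3,6-diarylcyclohexane-1,2,4,5-tetraone that the condensation formally delivers. Methyl glycidate is used as the racemate because its stereocentre is erased in step 3.

## Route

Step 1
Reactants: 1 4-bromophenol
Product: 2 (4-bromophenoxy)triisopropylsilane
Conditions: TIPSCl, imidazole, DMF, 23 °C
Reagents that add atoms: triisopropylsilyl chloride, CC(C)[Si](Cl)(C(C)C)C(C)C
Why: Standard imidazole-promoted O-silylation of a phenol; the bulky TIPS ether is chosen to withstand the Grignard step, the strongly basic key step and the acylation.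

Step 2
Reactants: 2 (4-bromophenoxy)triisopropylsilane; 3 methyl oxirane-2-carboxylate (racemic methyl glycidate)
Product: 5 methyl 2-hydroxy-3-[4-(triisopropylsilyloxy)phenyl]propanoate (racemic), via arylmagnesium bromide 4 (not isolated)
Conditions: Mg, THF, 40 °C; then CuI (10 mol%), 3, THF, −40 → −10 °C; aq. NH4Cl
Reagents that add atoms: none
Why: Copper-catalysed Grignard (organocuprate) opening of a glycidic ester at its unsubstituted CH2 carbon should outrun carbonyl addition at low temperature and give the 3-aryl-lactate; the carbinol centre is formed racemic on purpose because step 3 removes it.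

Step 3
Reactants: 5 methyl 2-hydroxy-3-[4-(triisopropylsilyloxy)phenyl]propanoate
Product: 6 methyl 2-oxo-3-[4-(triisopropylsilyloxy)phenyl]propanoate (expected to rest largely as its Z-enol)
Conditions: Dess–Martin periodinane, CH2Cl2, 0 → 23 °C
Reagents that add atoms: none
Why: Dess–Martin oxidation of a secondary α-hydroxy ester to the α-keto ester runs under non-basic conditions that spare the aryl silyl ether and avoid base-induced self-condensation of the product.

Step 4
Reactants: 6 methyl 2-oxo-3-[4-(triisopropylsilyloxy)phenyl]propanoate (two molecules)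
Product: 9 2,5-dihydroxy-3,6-bis[4-(triisopropylsilyloxy)phenyl]-1,4-benzoquinone, via lithium enolate 7 (not isolated), via open-chain Claisen adduct 8 (not isolated)
Conditions: LiN(SiMe3)2 (1.1 equiv per 6), THF, −78 °C (6 added to the base), then 23 → 55 °C; 1 M HCl
Reagents that add atoms: none
Why: Proposed new method: adding 6 to LiN(SiMe3)2 converts every molecule at once into the chelated lithium enolate 7, so no free ketone is left for the aldol–lactonisation that arylpyruvates normally undergo, and the only C–C bond-forming path is attack of the benzylic enolate carbon of one molecule on the lithium-activated ester carbonyl of a second one (addition–elimination, loss of methoxide) to give the open-chain adduct 8, whose remaining enolate carbon and ester then close the ring in the same way. The closest known reaction types are the Claisen–Dieckmann cyclodimerisation of diethyl succinate to diethyl succinylsuccinate and, in logic, the head-to-tail Claisen dimerisation of two 4-hydroxyphenylpyruvate units by which this ring system arises in nature; what is new is the use of a pre-formed 2-oxo ester enolate as both donor and acceptor. The ring is closed by a favoured 6-exo-trig (enolendo) Dieckmann acylation, and the 3,6-diarylcyclohexane-1,2,4,5-tetraone so formed is simply the keto tautomer of the 2,5-dihydroxy-1,4-benzoquinone, so no redox step follows. No stereocentre is formed. The step needs C- over O-acylation, cyclodimer over oligomer and head-to-tail regiochemistry: O-acylation and ester exchange stay reversible under the methoxide released whereas C-acylation ends in the doubly vinylogous carboxylate dianion of 9 (the thermodynamic sink), the second bond is made intramolecularly in a six-membered transition state, and each monomer has only one nucleophilic carbon and one acyl carbon. The TIPS ethers are chosen to resist lithium methoxide and to keep the enolate soluble in THF.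

Step 5
Reactants: 10 (E)-but-2-en-1-ol
Product: 11 [(2S,3S)-3-methyloxiran-2-yl]methanol
Conditions: Ti(OiPr)4 (5 mol%), L-(+)-diisopropyl tartrate (6 mol%), t-BuOOH, 4 Å MS, CH2Cl2, −20 °C; non-aqueous work-up, distillation
Reagents that add atoms: tert-butyl hydroperoxide, CC(C)(C)OO
Why: Sharpless asymmetric epoxidation: the titanium–L-(+)-tartrate complex delivers the peroxide oxygen to the face of the E-allylic alcohol that gives the (2S,3S)-epoxy alcohol, so both side-chain stereocentres are set here by the chiral catalyst and the trans relationship follows from the E-alkene.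

Step 6
Reactants: 11 [(2S,3S)-3-methyloxiran-2-yl]methanol
Product: 12 (2R,3S)-3-methyloxirane-2-carbaldehyde
Conditions: Pr4N[RuO4] (5 mol%), N-methylmorpholine N-oxide, 4 Å MS, CH2Cl2, 0 → 23 °C; silica pad; solution used directly
Reagents that add atoms: none
Why: Ley–Griffith oxidation is neutral and non-aqueous, which suits a small, water-soluble epoxy aldehyde; both stereocentres are untouched (the descriptor at C2 becomes R only through the change in CIP priorities).

Step 7
Reactants: 12 (2R,3S)-3-methyloxirane-2-carbaldehyde; 13 methyl bis(2,2,2-trifluoroethyl)phosphonoacetate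
Product: 14 methyl (2Z)-3-[(2S,3S)-3-methyloxiran-2-yl]prop-2-enoate
Conditions: KN(SiMe3)2, 18-crown-6, THF, −78 °C
Reagents that add atoms: none
Why: Still–Gennari variant of the Horner–Wadsworth–Emmons olefination: the electron-poor bis(trifluoroethyl) phosphonate with a dissociated potassium counter-ion eliminates from the kinetic adduct faster than it equilibrates, which should give the Z-enoate, and the epoxide carbons are not epimerised at −78 °C.

Step 8
Reactants: 14 methyl (2Z)-3-[(2S,3S)-3-methyloxiran-2-yl]prop-2-enoate
Product: 15 potassium (2Z)-3-[(2S,3S)-3-methyloxiran-2-yl]prop-2-enoate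
Conditions: KOSiMe3 (1.0 equiv), THF, 0 → 23 °C; salt collected by filtration
Reagents that add atoms: potassium trimethylsilanolate, C[Si](C)(C)[O-].[K+]
Why: Anhydrous silanolate cleavage of the methyl ester delivers the carboxylate salt directly, avoiding the free Z-epoxy acid, which is prone to acid-triggered lactonisation onto the epoxide.

Step 9
Reactants: 15 potassium (2Z)-3-[(2S,3S)-3-methyloxiran-2-yl]prop-2-enoate (2.4 equiv); 9 2,5-dihydroxy-3,6-bis[4-(triisopropylsilyloxy)phenyl]-1,4-benzoquinone
Product: 17 3,6-dioxo-2,5-bis[4-(triisopropylsilyloxy)phenyl]cyclohexa-1,4-diene-1,4-diyl bis{(2Z)-3-[(2S,3S)-3-methyloxiran-2-yl]prop-2-enoate}, via mixed anhydride 16 (not isolated)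
Conditions: 2,4,6-trichlorobenzoyl chloride, THF, 0 °C; then 9, Et3N, DMAP (20 mol%), toluene, −20 → 0 °C
Reagents that add atoms: none
Why: Yamaguchi esterification: the hindered mixed anhydride 16 transfers only the enoyl group (through the acylpyridinium ion) to the two acidic quinonoid hydroxyls, which Et3N turns into vinylogous carboxylates while the phenols stay blocked as TIPS ethers, and the 2,5-bis(acyloxy)-1,4-quinone is the stable acylation pattern of this core.

Step 10
Reactants: 17 bis-TIPS-protected diester
Product: 18 2,5-bis(4-hydroxyphenyl)-3,6-dioxocyclohexa-1,4-diene-1,4-diyl bis{(2Z)-3-[(2S,3S)-3-methyloxiran-2-yl]prop-2-enoate} (target, CNP0407724.1)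
Conditions: HF·pyridine, pyridine, THF, 0 → 23 °C; quench with Me3SiOMe
Reagents that add atoms: none
Why: Fluoride-driven cleavage of the aryl O–Si bonds with pyridine-buffered HF is mildly acidic and poorly nucleophilic, conditions under which the activated enol esters, the Z-enoates and the electron-poor vinyl epoxides are expected to persist.

## Compound list

1 | 4-bromophenol | Oc1ccc(Br)cc1 | starting material
2 | (4-bromophenoxy)triisopropylsilane | CC(C)[Si](Oc1ccc(Br)cc1)(C(C)C)C(C)C | intermediate
3 | methyl oxirane-2-carboxylate (racemic methyl glycidate) | COC(=O)C1CO1 | starting material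
4 | [4-(triisopropylsilyloxy)phenyl]magnesium bromide | CC(C)[Si](Oc1ccc([Mg]Br)cc1)(C(C)C)C(C)C | intermediate (not isolated)
5 | methyl 2-hydroxy-3-[4-(triisopropylsilyloxy)phenyl]propanoate (racemic) | COC(=O)C(O)Cc1ccc(O[Si](C(C)C)(C(C)C)C(C)C)cc1 | intermediate
6 | methyl 2-oxo-3-[4-(triisopropylsilyloxy)phenyl]propanoate (keto form drawn) | COC(=O)C(=O)Cc1ccc(O[Si](C(C)C)(C(C)C)C(C)C)cc1 | intermediate
7 | lithium (Z)-enolate of 6 | [Li+].[O-]/C(=C\c1ccc(O[Si](C(C)C)(C(C)C)C(C)C)cc1)C(=O)OC | intermediate (not isolated)
8 | methyl 2,4,5-trioxo-3,6-bis[4-(triisopropylsilyloxy)phenyl]hexanoate (present as its lithium enolate; neutral keto form drawn) | COC(=O)C(=O)C(c1ccc(O[Si](C(C)C)(C(C)C)C(C)C)cc1)C(=O)C(=O)Cc1ccc(O[Si](C(C)C)(C(C)C)C(C)C)cc1 | intermediate (not isolated)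
9 | 2,5-dihydroxy-3,6-bis[4-(triisopropylsilyloxy)phenyl]-1,4-benzoquinone | OC1=C(c2ccc(O[Si](C(C)C)(C(C)C)C(C)C)cc2)C(=O)C(O)=C(c2ccc(O[Si](C(C)C)(C(C)C)C(C)C)cc2)C1=O | intermediate
10 | (E)-but-2-en-1-ol | C/C=C/CO | starting material
11 | [(2S,3S)-3-methyloxiran-2-yl]methanol | C[C@@H]1O[C@H]1CO | intermediate
12 | (2R,3S)-3-methyloxirane-2-carbaldehyde | C[C@@H]1O[C@H]1C=O | intermediate
13 | methyl bis(2,2,2-trifluoroethyl)phosphonoacetate | COC(=O)CP(=O)(OCC(F)(F)F)OCC(F)(F)F | starting material
14 | methyl (2Z)-3-[(2S,3S)-3-methyloxiran-2-yl]prop-2-enoate | C[C@@H]1O[C@H]1/C=C\C(=O)OC | intermediate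
15 | potassium (2Z)-3-[(2S,3S)-3-methyloxiran-2-yl]prop-2-enoate | C[C@@H]1O[C@H]1/C=C\C(=O)[O-].[K+] | intermediate
16 | (2Z)-3-[(2S,3S)-3-methyloxiran-2-yl]prop-2-enoic 2,4,6-trichlorobenzoic anhydride | C[C@@H]1O[C@H]1/C=C\C(=O)OC(=O)c1c(Cl)cc(Cl)cc1Cl | intermediate (not isolated)
17 | 3,6-dioxo-2,5-bis[4-(triisopropylsilyloxy)phenyl]cyclohexa-1,4-diene-1,4-diyl bis{(2Z)-3-[(2S,3S)-3-methyloxiran-2-yl]prop-2-enoate} | C[C@@H]1O[C@H]1/C=C\C(=O)OC1=C(c2ccc(O[Si](C(C)C)(C(C)C)C(C)C)cc2)C(=O)C(OC(=O)/C=C\[C@@H]2O[C@H]2C)=C(c2ccc(O[Si](C(C)C)(C(C)C)C(C)C)cc2)C1=O | intermediate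
18 | 2,5-bis(4-hydroxyphenyl)-3,6-dioxocyclohexa-1,4-diene-1,4-diyl bis{(2Z)-3-[(2S,3S)-3-methyloxiran-2-yl]prop-2-enoate} | C[C@@H]1O[C@H]1/C=C\C(=O)OC1=C(c2ccc(O)cc2)C(=O)C(OC(=O)/C=C\[C@@H]2O[C@H]2C)=C(c2ccc(O)cc2)C1=O | target

## Step count and risks

Total step count: 10. Longest linear sequence: 6 steps (steps 1, 2, 3, 4, 9, 10; the side-chain branch 5, 6, 7, 8, 9, 10 is equally long).

Steps most likely to fail:

Step 4 (the proposed new method). The intermolecular C-acylation between two anionic enolates may be too slow. Cleavage of the aryl silyl ethers by lithium methoxide, reversible O-acylation to oligomeric enol esters or, if enolisation is incomplete, aldol addition with lactonisation could then consume the material. The fallback uses known chemistry and a different bond set; it leaves the route at 2 and comes back at 9. Bromine–lithium exchange on 2 (n-BuLi, THF, −78 °C), then B(OiPr)3 and dilute HCl, should give [4-(triisopropylsilyloxy)phenyl]boronic acid F1. Bromanil and NaOMe in MeOH give 2,5-dibromo-3,6-dimethoxy-1,4-benzoquinone F2. A twofold Suzuki–Miyaura coupling of F1 with F2 (Pd(PPh3)4, a zerovalent palladium complex, K2CO3, dioxane–water, 80 °C) should give 2,5-dimethoxy-3,6-bis[4-(triisopropylsilyloxy)phenyl]-1,4-benzoquinone F3. Its two vinylogous methyl esters are then hydrolysed by addition–elimination (aq. LiOH, THF, 23 °C; dilute HCl) to 9.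

Step 9. The enoyl group may isomerise from Z to E through reversible conjugate addition of DMAP to the acylpyridinium ion, or acylation of the weakly nucleophilic vinylogous carboxylate may be so slow that the mixed anhydride decays first. The fallback reverses the polarity; it leaves at 9 and comes back at 17. Oxalyl chloride with catalytic DMF in CH2Cl2 should convert the two vinylogous acid groups of 9 into vinylogous acid chlorides, giving 2,5-dichloro-3,6-bis[4-(triisopropylsilyloxy)phenyl]-1,4-benzoquinone F4. The carboxylate 15 (18-crown-6, MeCN, 23 °C) then displaces both chlorides by addition–elimination at the quinone carbons to give 17, with no activated form of the Z-enoic acid and no nucleophilic catalyst.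

Step 10. The activated enol-ester acyl groups may be lost to fluoride or pyridine, or the vinyl epoxide may be opened by HF, before both Si–O bonds are cleaved. The fallback removes the protecting groups before the acylation; it leaves at 9 and comes back at 18. Desilylation of 9 at this robust stage (HF·pyridine, THF, 23 °C) should give atromentin F5. Its two quinonoid hydroxyls are vinylogous carboxylic acids and far more acidic than the phenols, so exactly two equivalents of Et3N should deprotonate only these. Acylation with two equivalents of the mixed anhydride 16 (THF, −20 °C, no DMAP) should then leave the neutral phenols untouched and give 18 directly.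

Further compounds
F1 | step 4 | [4-(triisopropylsilyloxy)phenyl]boronic acid | CC(C)[Si](Oc1ccc(B(O)O)cc1)(C(C)C)C(C)C
F2 | step 4 | 2,5-dibromo-3,6-dimethoxy-1,4-benzoquinone | COC1=C(Br)C(=O)C(OC)=C(Br)C1=O
F3 | step 4 | 2,5-dimethoxy-3,6-bis[4-(triisopropylsilyloxy)phenyl]-1,4-benzoquinone | COC1=C(c2ccc(O[Si](C(C)C)(C(C)C)C(C)C)cc2)C(=O)C(OC)=C(c2ccc(O[Si](C(C)C)(C(C)C)C(C)C)cc2)C1=O
F4 | step 9 | 2,5-dichloro-3,6-bis[4-(triisopropylsilyloxy)phenyl]-1,4-benzoquinone | ClC1=C(c2ccc(O[Si](C(C)C)(C(C)C)C(C)C)cc2)C(=O)C(Cl)=C(c2ccc(O[Si](C(C)C)(C(C)C)C(C)C)cc2)C1=O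
F5 | step 10 | atromentin, 2,5-dihydroxy-3,6-bis(4-hydroxyphenyl)-1,4-benzoquinone | OC1=C(c2ccc(O)cc2)C(=O)C(O)=C(c2ccc(O)cc2)C1=O
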